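## Structural features

The target is a biflavone built on a 2,2-dimethylchroman, a benzene ring fused to a dihydropyran whose O1–C2 bond is a tertiary alkyl aryl ether. Chroman C6 is C2 of a 5,7-dihydroxychromen-4-one, so the chroman benzene ring acts as ring B of the first flavone. Chroman C8 is bonded to C8 of apigenin, that is, to ring A of the second flavone. There is no stereocentre; the C8–C8 biaryl bond has three ortho oxygen substituents (chroman O1, apigenin C7–OH, apigenin O1) and is crowded, but carries no axial descriptor. The fragile parts are: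
- the tertiary ether, which ionises with strong Lewis acids;
- the 5-hydroxy-8-arylflavone, where acid-promoted ring opening and reclosure can move the aryl group to C6;
- both pyranones, which are opened by hydroxide or alkoxide;
- the five phenols, two of them chelated to a C4 carbonyl, which are air-sensitive once ionised.

The real difficulty is the hindered, electron-rich biaryl bond together with two pyranones that must be built in opposite senses on one central ring, each with unambiguous regiochemistry. The key step exploits the array aryl–C4(=O)–C3H=C2(aryl)–O1 found in both pyranones: each C2–C3 bond can be made by moving an acyl group from a phenolic oxygen onto an acetyl carbon. For the first flavone the acyl donor is the carboxyl carbon on chroman C6; for the apigenin unit the acetyl group on the ring bonded to chroman C8 receives a 4-oxygenated benzoyl group.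

## Logic of the disconnections

17 from 16. The five O–CH2Ph bonds are cut. Benzyl is chosen over methyl because hydrogenolysis is neutral, whereas the boron trihalide needed for five methyl ethers could ionise the tertiary O1–C2 bond of the chroman and promote the 8-to-6 aryl shift. The gain is one kind of protecting group on every phenol from the start. The demand is that the cleavage must not reduce the two C2–C3 double bonds.

16 from 15. The O1–C2 bond of each pyranone is cut, which opens both heterocycles to o-hydroxyaryl 1,3-diketones. The demand is that only one phenol per diketone is free, so that the apigenin ring cannot close toward the 6-aryl isomer, and that the acid is mild enough for the benzyl ethers.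

15 from 14. The C2–C3 bond of each future pyranone is cut and traced back to an aryl ester next to an acetyl group. This is the strategic cut: two C–C bonds become two C–O bonds. The skeletons of 14 and 15 were checked atom by atom against 17 and need no correction; only the phenol protecting groups differ from an all-methyl version. The forward step needs at least four equivalents of base and strict site fidelity of the two enolates.

14 from 13 and 7. The ester C(=O)–O bond between the carboxyl carbon on chroman C6 and the phenol oxygen of 7 is cut. It is formed last because it is the more exposed of the two base-labile esters. The demand is a neutral coupling that leaves the first aryl ester intact.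

13 from 10 and 11. The ester C(=O)–O bond at the crowded phenol is cut. This leads back to a robust hydroxy acid. The demand is acylation of a chelated, doubly ortho-substituted phenol while a free carboxyl group is present.

10 from 6 and 8. The biaryl bond between chroman C8 and the future apigenin C8 is cut, and the carboxyl group is traced back to its methyl ester. The coupling is placed before either aryl ester exists, so aqueous base is harmless. Boron is put on the chroman because a boronate on the ring with two ortho oxygens would protodeboronate. The demand is a coupling that joins two ortho-substituted partners.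

8 from 7. The C3–I bond is cut. The demand is iodination ortho to the free hydroxyl and not between the two benzyloxy groups.

6 from 5 from 4. The C8–B bond and then the C8–Br bond are cut. C8 is the only position ortho to the ring oxygen, so the halogenation should need no control element.

4 from 3 from 1 and 2. The chroman O1–C2 bond is cut, then the C4–C4a bond between the ring and the allylic CH2. This leads to two bulk chemicals. The demand is C-alkylation of a phenoxide in preference to O-alkylation.

## Other disconnections considered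

Alternative 1: The cut runs through ring A of the apigenin unit. C8–C8a and C6–C7 are disconnected and C4a–C8a is broken and re-formed, so ring A is grown on the chroman.
- Forward step: heating 3-ethoxycyclobut-2-en-1-one A1 with the silyl ynol ether triisopropyl{[(6-bromo-2,2-dimethylchroman-8-yl)ethynyl]oxy}silane A2. Four-electron opening of A1, ketene–alkyne [2+2] addition, a second four-electron opening and a six-electron closure should give 2-(6-bromo-2,2-dimethylchroman-8-yl)-5-ethoxy-3-(triisopropylsilyloxy)phenol A3.
- In favour: the crowded biaryl bond exists before the ring does, so no cross-coupling of two ortho-substituted partners is needed. On this point the alternative is better than the chosen plan, whose step 6 must force such a coupling. The cascade is thermal and neutral. The three ring A oxygens emerge differentiated, which is at least the equal of the regiocontrol that step 5 has to deliver.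
- Against: A3 has no carbon at C4a, so the pyranone acyl group would have to be put onto an electron-rich ring with two open positions. A2 needs several steps from a chroman carboxylate. The bromide at chroman C6 must still become a carboxyl derivative. The O5 ethyl ether needs a Lewis-acid dealkylation next to the tertiary ether.
- Comparison: structurally A3 is much further from 17 than 14 is. Mechanistically the pericyclic cascade is gentler than an anionic acyl transfer. In step count it should be clearly longer than eleven steps, because its key step builds one carbocycle while step 9 prepares both heterocycles at once.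

Alternative 2: The cut removes chroman C3–C4 and O1–C2 from a complete, O-methylated biflavone.
- Forward step: heating the o-hydroxybenzyl alcohol 8-[5-(5,7-dimethoxy-4-oxo-4H-chromen-2-yl)-2-hydroxy-3-(hydroxymethyl)phenyl]-5,7-dimethoxy-2-(4-methoxyphenyl)-4H-chromen-4-one A4 should dehydrate it to the ortho-quinone methide A5. A5 would add 2-methylpropene A6 in an inverse-demand hetero-[4+2] reaction to give the pentamethyl ether A7 of the target.
- In favour: the regiochemistry follows from polarity (oxygen to the disubstituted alkene carbon). The two flavones could be made separately and joined by cross-coupling; this convergence is a point on which the alternative is better than the largely linear chosen plan. A7 is the methyl analogue of 16, so the end game is equal in length.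
- Against: A6 is a gas and only a weakly nucleophilic alkene, whereas A5 would react best with enol ethers or styrenes, so self-condensation of A5 is a serious competitor. A4 needs a sixth, separately addressable oxygen and an extra one-carbon unit. The chroman is available in two simple steps at the start, so postponing it buys nothing. The five methyl ethers of A7 call for exactly the boron trihalide treatment that endangers the tertiary ether.
- Comparison: the cycloaddition is mechanistically sound, but with this alkene it is less dependable than the intramolecular acyl transfer, and the overall count would be no lower.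

Alternative 3: The cut is chroman O1–C8a.
- Forward step: the tertiary alkoxide of methyl 3-[5,7-dimethoxy-2-(4-methoxyphenyl)-4-oxo-4H-chromen-8-yl]-4-fluoro-5-(3-hydroxy-3-methylbutyl)benzoate A8 would attack the fluorine-bearing carbon, activated by the para ester. Addition–elimination would displace fluorine and give methyl 8-[5,7-dimethoxy-2-(4-methoxyphenyl)-4-oxo-4H-chromen-8-yl]-2,2-dimethylchroman-6-carboxylate A9.
- In favour: the tertiary ether is formed irreversibly under basic, non-cationic conditions. In principle this is cleaner than an acid-mediated closure and is a point on which the alternative is the equal of step 2 or better.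
- Against: the alkoxide must be generated beside a base-sensitive pyranone and a methyl ester. The reacting carbon lies between the side chain and the bulky apigenin unit. A8 is a 1,2,3,5-tetrasubstituted fluoroarene that would need a long synthesis. A9 still lacks one pyranone and still carries methyl ethers.
- Comparison: the step solves a ring closure that the chosen plan achieves in step 2 on a simple substrate with no competing pathway, so it adds steps without removing a risk.

Key step: step 9

Assumption: the target has no axial descriptor, so the C8–C8 axis is treated as configurationally undefined and no atroposelective step is planned.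
Assumption: 2-hydroxy-4,6-bis(benzyloxy)acetophenone and 4-(benzyloxy)benzoyl chloride are treated as catalogue compounds.

## Route

Step 1
Reactants: 1 methyl 4-hydroxybenzoate; 2 1-bromo-3-methylbut-2-ene
Product: 3 methyl 4-hydroxy-3-(3-methylbut-2-en-1-yl)benzoate
Conditions: NaH, toluene, 0 °C to rt; then 2, rt to 40 °C
Reagents that add atoms: none
Why: Ortho C-alkylation of a phenoxide: the sodium phenoxide reacts in toluene as a tight ion pair, which steers the allylic bromide to the ortho carbon; the para position is blocked, and the O-prenyl ether by-product should be removable by base extraction.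

Step 2
Reactants: 3 methyl 4-hydroxy-3-(3-methylbut-2-en-1-yl)benzoate
Product: 4 methyl 2,2-dimethylchroman-6-carboxylate
Conditions: Amberlyst 15, toluene, 60 °C
Reagents that add atoms: none
Why: Acid-catalysed Markovnikov hydroalkoxylation: protonation of the trisubstituted alkene gives the tertiary cation, which the neighbouring phenol oxygen traps in a 6-endo closure, the classical cyclisation of ortho-prenylphenols.

Step 3
Reactants: 4 methyl 2,2-dimethylchroman-6-carboxylate
Product: 5 methyl 8-bromo-2,2-dimethylchroman-6-carboxylate
Conditions: Br2, NaOAc, AcOH, rt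
Reagents that add atoms: bromine, BrBr
Why: Electrophilic aromatic bromination: C8 is the only position ortho to the ring oxygen (para is occupied) and is meta to the ester, so one monobromide is expected; NaOAc buffers the HBr and protects the tertiary ether.

Step 4
Reactants: 5 methyl 8-bromo-2,2-dimethylchroman-6-carboxylate
Product: 6 methyl 2,2-dimethyl-8-(4,4,5,5-tetramethyl-1,3,2-dioxaborolan-2-yl)chroman-6-carboxylate
Conditions: B2pin2, Pd(dppf)Cl2 (3 mol %), KOAc, 1,4-dioxane, 90 °C
Reagents that add atoms: bis(pinacolato)diboron, CC1(C)OB(OC1(C)C)B1OC(C)(C)C(C)(C)O1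
Why: Miyaura borylation: oxidative addition of the aryl bromide to zerovalent palladium, acetate-assisted transmetalation from the diboron and reductive elimination; KOAc is too weak a base to harm the methyl ester.

Step 5
Reactants: 7 1-[2,4-bis(benzyloxy)-6-hydroxyphenyl]ethan-1-one
Product: 8 1-[4,6-bis(benzyloxy)-2-hydroxy-3-iodophenyl]ethan-1-one
Conditions: BnMe3N·ICl2, NaHCO3, CH2Cl2–MeOH, rt
Reagents that add atoms: benzyltrimethylammonium dichloroiodate, C[N+](C)(C)Cc1ccccc1.Cl[I-]Cl
Why: Electrophilic iodination of a chelated phenol: C3 is ortho to the hydroxyl, para to a benzyloxy group and has the small OH as neighbour, whereas C5 lies between two benzyloxy groups; the mild reagent and bicarbonate buffer should stop at mono-iodination.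

Step 6
Reactants: 6 methyl 2,2-dimethyl-8-(4,4,5,5-tetramethyl-1,3,2-dioxaborolan-2-yl)chroman-6-carboxylate; 8 1-[4,6-bis(benzyloxy)-2-hydroxy-3-iodophenyl]ethan-1-one
Product: 10 8-[3-acetyl-4,6-bis(benzyloxy)-2-hydroxyphenyl]-2,2-dimethylchroman-6-carboxylic acid, via biaryl methyl ester 9 (not isolated)
Conditions: Pd(OAc)2 (5 mol %), SPhos (10 mol %), K3PO4, 1,4-dioxane–H2O, 80 °C; then LiOH, H2O, 60 °C; then 1 M HCl
Reagents that add atoms: lithium hydroxide, [Li+].[OH-]
Why: Suzuki–Miyaura coupling with a dialkylbiarylphosphine made for ortho-substituted partners forms the hindered biaryl bond; no base-labile aryl ester is present yet, so aqueous phosphate is harmless and LiOH added to the same pot saponifies the methyl ester.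

Step 7
Reactants: 10 8-[3-acetyl-4,6-bis(benzyloxy)-2-hydroxyphenyl]-2,2-dimethylchroman-6-carboxylic acid; 11 4-(benzyloxy)benzoyl chloride
Product: 13 8-[3-acetyl-4,6-bis(benzyloxy)-2-{[4-(benzyloxy)benzoyl]oxy}phenyl]-2,2-dimethylchroman-6-carboxylic acid, via mixed anhydride 12 (not isolated)
Conditions: 11 (3 equiv), Et3N, DMAP (0.2 equiv), CH2Cl2, 0 °C to rt; then pyridine–H2O, rt
Reagents that add atoms: water, O
Why: DMAP-catalysed O-acylation of the chelated, doubly flanked phenol; the carboxyl group is tied up meanwhile as a mixed anhydride, which is far more electrophilic than the new aryl ester and is hydrolysed selectively by aqueous pyridine.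

Step 8
Reactants: 13 8-[3-acetyl-4,6-bis(benzyloxy)-2-{[4-(benzyloxy)benzoyl]oxy}phenyl]-2,2-dimethylchroman-6-carboxylic acid; 7 1-[2,4-bis(benzyloxy)-6-hydroxyphenyl]ethan-1-one
Product: 14 2-acetyl-3,5-bis(benzyloxy)phenyl 8-[3-acetyl-4,6-bis(benzyloxy)-2-{[4-(benzyloxy)benzoyl]oxy}phenyl]-2,2-dimethylchroman-6-carboxylate
Conditions: DCC, DMAP (0.2 equiv), CH2Cl2, rt
Reagents that add atoms: none
Why: Steglich esterification: 13 has no free hydroxyl, so the only ester that can form joins its carboxyl group to the phenol of 7, and the neutral conditions leave the first aryl ester and both acetyl groups alone.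

Step 9
Reactants: 14 2-acetyl-3,5-bis(benzyloxy)phenyl 8-[3-acetyl-4,6-bis(benzyloxy)-2-{[4-(benzyloxy)benzoyl]oxy}phenyl]-2,2-dimethylchroman-6-carboxylate
Product: 15 1-[2,4-bis(benzyloxy)-6-hydroxyphenyl]-3-{8-[4,6-bis(benzyloxy)-3-{3-[4-(benzyloxy)phenyl]-3-oxopropanoyl}-2-hydroxyphenyl]-2,2-dimethylchroman-6-yl}propane-1,3-dione
Conditions: LiHMDS (6 equiv), THF (0.02 M), −78 °C to rt; then 1 M HCl
Reagents that add atoms: none
Why: This is a two-fold Baker–Venkataraman rearrangement, the known base-induced O-to-C acyl shift of o-acyloxyacetophenones to o-hydroxyaryl 1,3-diketones, applied at two sites of one molecule. LiHMDS turns both methyl ketones into enolates; the carbon of each adds to the carbonyl of the ester on the adjacent ring oxygen through a six-membered cyclic array, the adduct collapses with loss of the aryloxide, and the diketone formed is deprotonated again at once, which takes it out of the equilibrium. On the ring attached to chroman C8 the 4-(benzyloxy)benzoyl group migrates, and on the other ring the chroman-6-carbonyl group migrates, so the two new C–C bonds are C2–C3 of the two future pyranones. No ring is closed and no stereocentre is formed. The selectivity needed is site fidelity, each enolate acylating only at the ester of its own ring; it is secured by geometry, since the neighbouring ester is reached through a six-membered transition state whereas the distant ester would require a large ring across the twisted biaryl, and intermolecular transfer is held back by dilution. A non-nucleophilic amide base is used so that the base itself does not cleave the two activated aryl esters, and six equivalents keep both phenoxides and both diketonates ionised. The crowded aroyl ester beside the biaryl axis should still react because its nucleophile is tethered next to it.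

Step 10
Reactants: 15 1-[2,4-bis(benzyloxy)-6-hydroxyphenyl]-3-{8-[4,6-bis(benzyloxy)-3-{3-[4-(benzyloxy)phenyl]-3-oxopropanoyl}-2-hydroxyphenyl]-2,2-dimethylchroman-6-yl}propane-1,3-dione
Product: 16 5,7-bis(benzyloxy)-8-{6-[5,7-bis(benzyloxy)-4-oxo-4H-chromen-2-yl]-2,2-dimethylchroman-8-yl}-2-[4-(benzyloxy)phenyl]-4H-chromen-4-one
Conditions: H2SO4 (cat.), AcOH, 60 °C
Reagents that add atoms: none
Why: Acid-catalysed cyclodehydration of o-hydroxyaryl 1,3-diketones: each phenol adds 6-exo-trig to the distal carbonyl and the 2-hydroxychromanone loses water; because every other ring A oxygen is benzylated, only the phenol freed in step 9 can close, which fixes the 8-aryl orientation of the apigenin unit.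

Step 11
Reactants: 16 5,7-bis(benzyloxy)-8-{6-[5,7-bis(benzyloxy)-4-oxo-4H-chromen-2-yl]-2,2-dimethylchroman-8-yl}-2-[4-(benzyloxy)phenyl]-4H-chromen-4-one
Product: 17 8-[6-(5,7-dihydroxy-4-oxo-4H-chromen-2-yl)-2,2-dimethylchroman-8-yl]-5,7-dihydroxy-2-(4-hydroxyphenyl)-4H-chromen-4-one (CNP0127025.0)
Conditions: H2 (1 atm), Pd/C, THF–MeOH, rt
Reagents that add atoms: none
Why: Hydrogenolysis of aryl benzyl ethers is neutral, so neither the tertiary chroman ether nor the acid-sensitive 5-hydroxy-8-arylflavone is at risk; the pyranone double bonds are aryl-conjugated vinylogous esters and should be reduced far more slowly than the O-benzyl bonds are cleaved.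

## Compound list

1 | methyl 4-hydroxybenzoate | COC(=O)c1ccc(O)cc1 | starting material
2 | 1-bromo-3-methylbut-2-ene | CC(C)=CCBr | starting material
3 | methyl 4-hydroxy-3-(3-methylbut-2-en-1-yl)benzoate | COC(=O)c1ccc(O)c(CC=C(C)C)c1 | intermediate
4 | methyl 2,2-dimethylchroman-6-carboxylate | COC(=O)c1ccc2c(c1)CCC(C)(C)O2 | intermediate
5 | methyl 8-bromo-2,2-dimethylchroman-6-carboxylate | COC(=O)c1cc(Br)c2c(c1)CCC(C)(C)O2 | intermediate
6 | methyl 2,2-dimethyl-8-(4,4,5,5-tetramethyl-1,3,2-dioxaborolan-2-yl)chroman-6-carboxylate | COC(=O)c1cc(B3OC(C)(C)C(C)(C)O3)c2c(c1)CCC(C)(C)O2 | intermediate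
7 | 1-[2,4-bis(benzyloxy)-6-hydroxyphenyl]ethan-1-one | CC(=O)c1c(O)cc(OCc2ccccc2)cc1OCc1ccccc1 | starting material
8 | 1-[4,6-bis(benzyloxy)-2-hydroxy-3-iodophenyl]ethan-1-one | CC(=O)c1c(O)c(I)c(OCc2ccccc2)cc1OCc1ccccc1 | intermediate
9 | methyl 8-[3-acetyl-4,6-bis(benzyloxy)-2-hydroxyphenyl]-2,2-dimethylchroman-6-carboxylate | COC(=O)c1cc(-c3c(O)c(C(C)=O)c(OCc4ccccc4)cc3OCc3ccccc3)c2c(c1)CCC(C)(C)O2 | intermediate (not isolated)
10 | 8-[3-acetyl-4,6-bis(benzyloxy)-2-hydroxyphenyl]-2,2-dimethylchroman-6-carboxylic acid | OC(=O)c1cc(-c3c(O)c(C(C)=O)c(OCc4ccccc4)cc3OCc3ccccc3)c2c(c1)CCC(C)(C)O2 | intermediate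
11 | 4-(benzyloxy)benzoyl chloride | O=C(Cl)c1ccc(OCc2ccccc2)cc1 | starting material
12 | 8-[3-acetyl-4,6-bis(benzyloxy)-2-{[4-(benzyloxy)benzoyl]oxy}phenyl]-2,2-dimethylchroman-6-carboxylic 4-(benzyloxy)benzoic anhydride | O=C(OC(=O)c1ccc(OCc2ccccc2)cc1)c1cc(-c3c(OC(=O)c4ccc(OCc5ccccc5)cc4)c(C(C)=O)c(OCc4ccccc4)cc3OCc3ccccc3)c2c(c1)CCC(C)(C)O2 | intermediate (not isolated)
13 | 8-[3-acetyl-4,6-bis(benzyloxy)-2-{[4-(benzyloxy)benzoyl]oxy}phenyl]-2,2-dimethylchroman-6-carboxylic acid | OC(=O)c1cc(-c3c(OC(=O)c4ccc(OCc5ccccc5)cc4)c(C(C)=O)c(OCc4ccccc4)cc3OCc3ccccc3)c2c(c1)CCC(C)(C)O2 | intermediate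
14 | 2-acetyl-3,5-bis(benzyloxy)phenyl 8-[3-acetyl-4,6-bis(benzyloxy)-2-{[4-(benzyloxy)benzoyl]oxy}phenyl]-2,2-dimethylchroman-6-carboxylate | CC(=O)c1c(OCc2ccccc2)cc(OCc2ccccc2)cc1OC(=O)c1cc(-c3c(OC(=O)c4ccc(OCc5ccccc5)cc4)c(C(C)=O)c(OCc4ccccc4)cc3OCc3ccccc3)c2c(c1)CCC(C)(C)O2 | intermediate
15 | 1-[2,4-bis(benzyloxy)-6-hydroxyphenyl]-3-{8-[4,6-bis(benzyloxy)-3-{3-[4-(benzyloxy)phenyl]-3-oxopropanoyl}-2-hydroxyphenyl]-2,2-dimethylchroman-6-yl}propane-1,3-dione | O=C(CC(=O)c1c(O)cc(OCc2ccccc2)cc1OCc1ccccc1)c1cc(-c3c(O)c(C(=O)CC(=O)c4ccc(OCc5ccccc5)cc4)c(OCc4ccccc4)cc3OCc3ccccc3)c2c(c1)CCC(C)(C)O2 | intermediate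
16 | 5,7-bis(benzyloxy)-8-{6-[5,7-bis(benzyloxy)-4-oxo-4H-chromen-2-yl]-2,2-dimethylchroman-8-yl}-2-[4-(benzyloxy)phenyl]-4H-chromen-4-one | CC1(C)CCc2cc(-c3cc(=O)c4c(OCc5ccccc5)cc(OCc5ccccc5)cc4o3)cc(-c3c(OCc4ccccc4)cc(OCc4ccccc4)c4c(=O)cc(-c5ccc(OCc6ccccc6)cc5)oc34)c2O1 | intermediate
17 | 8-[6-(5,7-dihydroxy-4-oxo-4H-chromen-2-yl)-2,2-dimethylchroman-8-yl]-5,7-dihydroxy-2-(4-hydroxyphenyl)-4H-chromen-4-one | CC1(C)CCc2cc(-c3cc(=O)c4c(O)cc(O)cc4o3)cc(-c3c(O)cc(O)c4c(=O)cc(-c5ccc(O)cc5)oc34)c2O1 | target

## Step count and least certain steps

Total: 11 steps. Longest linear sequence: 10 steps (steps 1 to 4 and 6 to 11); step 5 is a one-step branch.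

Step 9 (key step). The most likely failures are incomplete acyl transfer at the crowded ester beside the biaryl axis, or cleavage of an aryl ester by adventitious hydroxide before its enolate captures it. The fallback sets out from 10 and returns at 16; it makes the apigenin pyranone by the chalcone route and leaves a single acyl transfer.
- 10 is condensed with 4-(benzyloxy)benzaldehyde (KOH, EtOH–THF, Claisen–Schmidt) to 8-{4,6-bis(benzyloxy)-3-[(E)-3-(4-benzyloxyphenyl)prop-2-enoyl]-2-hydroxyphenyl}-2,2-dimethylchroman-6-carboxylic acid F1.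
- Oxidative cyclisation (I2 cat., DMSO, 120 °C) should give 8-{5,7-bis(benzyloxy)-2-[4-(benzyloxy)phenyl]-4-oxo-4H-chromen-8-yl}-2,2-dimethylchroman-6-carboxylic acid F2.
- Steglich esterification with 7 should give 2-acetyl-3,5-bis(benzyloxy)phenyl 8-{5,7-bis(benzyloxy)-2-[4-(benzyloxy)phenyl]-4-oxo-4H-chromen-8-yl}-2,2-dimethylchroman-6-carboxylate F3.
- A single Baker–Venkataraman shift (LiHMDS, 3 equiv) should give 1-[2,4-bis(benzyloxy)-6-hydroxyphenyl]-3-(8-{5,7-bis(benzyloxy)-2-[4-(benzyloxy)phenyl]-4-oxo-4H-chromen-8-yl}-2,2-dimethylchroman-6-yl)propane-1,3-dione F4.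
- Acid cyclodehydration as in step 10 returns 16.

Step 6. Oxidative addition into the electron-rich iodophenoxide and transmetalation at the ortho-substituted boronate may be slow, so that protodeboronation and reductive deiodination outrun coupling. The fallback sets out from 8 (with 6) and returns at 9, which is saponified to 10 as in step 6.
- 8 is masked (MOMCl, i-Pr2NEt, CH2Cl2) as 1-[4,6-bis(benzyloxy)-3-iodo-2-(methoxymethoxy)phenyl]ethan-1-one F5, which is no longer a phenoxide under the coupling conditions.
- Suzuki coupling with 6 should give methyl 8-[3-acetyl-4,6-bis(benzyloxy)-2-(methoxymethoxy)phenyl]-2,2-dimethylchroman-6-carboxylate F6.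
- HCl in MeOH removes the acetal and gives 9.

Step 7. Acylation of the chelated, doubly flanked phenol may be sluggish, and acyl scrambling through the mixed anhydride may lead to oligoesters. The fallback sets out from 10 and returns at 14, reversing the order of the two esterifications.
- 10 is esterified with an excess of 7 (DCC, DMAP), relying on the lower reactivity of its own hindered phenol, to give 2-acetyl-3,5-bis(benzyloxy)phenyl 8-[3-acetyl-4,6-bis(benzyloxy)-2-hydroxyphenyl]-2,2-dimethylchroman-6-carboxylate F7.
- The remaining phenol is then acylated with 11 (Et3N, stoichiometric DMAP, CH2Cl2, 40 °C) to give 14.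

Step 1. O-alkylation and double alkylation may compete with the ortho C-alkylation. The fallback sets out from 1 and returns at 4.
- 1 is O-alkylated with 3-chloro-3-methylbut-1-yne (K2CO3, KI, CuI cat., acetone) to methyl 4-[(2-methylbut-3-yn-2-yl)oxy]benzoate F8.
- Heating in N,N-diethylaniline (about 190 °C) should bring about propargyl Claisen rearrangement, 1,5-hydrogen shift and six-electron closure to methyl 2,2-dimethyl-2H-chromene-6-carboxylate F9.
- Hydrogenation of the C3–C4 double bond (H2, Pd/C) gives 4.

Step 11. The pyranone double bonds may be over-reduced, or debenzylation may stall because partly deprotected material precipitates. The fallback sets out from 16 and returns at 17: Lewis-acid debenzylation with BCl3 and pentamethylbenzene as cation scavenger in CH2Cl2 at −78 °C, a temperature at which the tertiary ether should survive.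

## Further compounds

F1 | step 9 | 8-{4,6-bis(benzyloxy)-3-[(E)-3-(4-benzyloxyphenyl)prop-2-enoyl]-2-hydroxyphenyl}-2,2-dimethylchroman-6-carboxylic acid | OC(=O)c1cc(-c3c(O)c(C(=O)/C=C/c4ccc(OCc5ccccc5)cc4)c(OCc4ccccc4)cc3OCc3ccccc3)c2c(c1)CCC(C)(C)O2
F2 | step 9 | 8-{5,7-bis(benzyloxy)-2-[4-(benzyloxy)phenyl]-4-oxo-4H-chromen-8-yl}-2,2-dimethylchroman-6-carboxylic acid | OC(=O)c1cc(-c3c(OCc4ccccc4)cc(OCc4ccccc4)c4c(=O)cc(-c5ccc(OCc6ccccc6)cc5)oc34)c2c(c1)CCC(C)(C)O2
F3 | step 9 | 2-acetyl-3,5-bis(benzyloxy)phenyl 8-{5,7-bis(benzyloxy)-2-[4-(benzyloxy)phenyl]-4-oxo-4H-chromen-8-yl}-2,2-dimethylchroman-6-carboxylate | CC(=O)c1c(OCc2ccccc2)cc(OCc2ccccc2)cc1OC(=O)c1cc(-c3c(OCc4ccccc4)cc(OCc4ccccc4)c4c(=O)cc(-c5ccc(OCc6ccccc6)cc5)oc34)c2c(c1)CCC(C)(C)O2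
F4 | step 9 | 1-[2,4-bis(benzyloxy)-6-hydroxyphenyl]-3-(8-{5,7-bis(benzyloxy)-2-[4-(benzyloxy)phenyl]-4-oxo-4H-chromen-8-yl}-2,2-dimethylchroman-6-yl)propane-1,3-dione | O=C(CC(=O)c1c(O)cc(OCc2ccccc2)cc1OCc1ccccc1)c1cc(-c3c(OCc4ccccc4)cc(OCc4ccccc4)c4c(=O)cc(-c5ccc(OCc6ccccc6)cc5)oc34)c2c(c1)CCC(C)(C)O2
F5 | step 6 | 1-[4,6-bis(benzyloxy)-3-iodo-2-(methoxymethoxy)phenyl]ethan-1-one | CC(=O)c1c(OCOC)c(I)c(OCc2ccccc2)cc1OCc1ccccc1
F6 | step 6 | methyl 8-[3-acetyl-4,6-bis(benzyloxy)-2-(methoxymethoxy)phenyl]-2,2-dimethylchroman-6-carboxylate | COC(=O)c1cc(-c3c(OCOC)c(C(C)=O)c(OCc4ccccc4)cc3OCc3ccccc3)c2c(c1)CCC(C)(C)O2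
F7 | step 7 | 2-acetyl-3,5-bis(benzyloxy)phenyl 8-[3-acetyl-4,6-bis(benzyloxy)-2-hydroxyphenyl]-2,2-dimethylchroman-6-carboxylate | CC(=O)c1c(OCc2ccccc2)cc(OCc2ccccc2)cc1OC(=O)c1cc(-c3c(O)c(C(C)=O)c(OCc4ccccc4)cc3OCc3ccccc3)c2c(c1)CCC(C)(C)O2
F8 | step 1 | methyl 4-[(2-methylbut-3-yn-2-yl)oxy]benzoate | COC(=O)c1ccc(OC(C)(C)C#C)cc1
F9 | step 1 | methyl 2,2-dimethyl-2H-chromene-6-carboxylate | COC(=O)c1ccc2c(c1)C=CC(C)(C)O2
F0 | step 11 | none | none
A1 | alternative 1 | 3-ethoxycyclobut-2-en-1-one | CCOC1=CC(=O)C1
A2 | alternative 1 | triisopropyl{[(6-bromo-2,2-dimethylchroman-8-yl)ethynyl]oxy}silane | CC(C)[Si](OC#Cc1cc(Br)cc2c1OC(C)(C)CC2)(C(C)C)C(C)C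
A3 | alternative 1 | 2-(6-bromo-2,2-dimethylchroman-8-yl)-5-ethoxy-3-(triisopropylsilyloxy)phenol | CCOc1cc(O)c(-c2cc(Br)cc3c2OC(C)(C)CC3)c(O[Si](C(C)C)(C(C)C)C(C)C)c1
A4 | alternative 2 | 8-[5-(5,7-dimethoxy-4-oxo-4H-chromen-2-yl)-2-hydroxy-3-(hydroxymethyl)phenyl]-5,7-dimethoxy-2-(4-methoxyphenyl)-4H-chromen-4-one | OCc1cc(-c2cc(=O)c3c(OC)cc(OC)cc3o2)cc(-c2c(OC)cc(OC)c3c(=O)cc(-c4ccc(OC)cc4)oc23)c1O
A5 | alternative 2 | ortho-quinone methide formed from A4 by loss of water | C=C1C=C(-c2cc(=O)c3c(OC)cc(OC)cc3o2)C=C(-c2c(OC)cc(OC)c3c(=O)cc(-c4ccc(OC)cc4)oc23)C1=O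
A6 | alternative 2 | 2-methylpropene | CC(C)=C
A7 | alternative 2 | pentamethyl ether of the target | CC1(C)CCc2cc(-c3cc(=O)c4c(OC)cc(OC)cc4o3)cc(-c3c(OC)cc(OC)c4c(=O)cc(-c5ccc(OC)cc5)oc34)c2O1
A8 | alternative 3 | methyl 3-[5,7-dimethoxy-2-(4-methoxyphenyl)-4-oxo-4H-chromen-8-yl]-4-fluoro-5-(3-hydroxy-3-methylbutyl)benzoate | COC(=O)c1cc(CCC(C)(C)O)c(F)c(-c2c(OC)cc(OC)c3c(=O)cc(-c4ccc(OC)cc4)oc23)c1
A9 | alternative 3 | methyl 8-[5,7-dimethoxy-2-(4-methoxyphenyl)-4-oxo-4H-chromen-8-yl]-2,2-dimethylchroman-6-carboxylate | COC(=O)c1cc2c(c(-c3c(OC)cc(OC)c4c(=O)cc(-c5ccc(OC)cc5)oc34)c1)OC(C)(C)CC2
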